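The earlier runs and the new flask were computed for substances that don't exist; noise was put on by code.

Starting material and product add up to 99.7% at 15.0 h in the elm flask, within a few readings' scatter of the charge, so I count what leaves the one as the other. What I have to decide for the next plate is whether elm deserves its full time or the next wells need a different charge.

common to all: starting material 0.50 M (fed, over 30 min)
- elm: reagent 0.30 M; free catalyst 0.25 mM; the very flask that is asked about, followed so far
- ash: reagent 0.30 M; free catalyst 0.12 mM; run made earlier
- flask: reagent 0.300 M; free catalyst 0.25 mM; time 30 h

| run | time / h | starting material / % | product / % |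
|---|---|---|---|
| elm | 1.33 | 92.2 | 7.1 |
| elm | 2.00 | 88.5 | 11.5 |
| elm | 3.00 | 83.1 | 16.1 |
| elm | 5.00 | 74.9 | 25.4 |
| elm | 10.0 | 59.3 | 40.4 |
| elm | 15.0 | 50.4 | 49.3 |
| ash | 1.00 | 97.4 | 3.1 |
| ash | 1.50 | 95.3 | 4.7 |
| ash | 2.50 | 92.8 | 7.8 |
| ash | 4.00 | 88.6 | 11.8 |
| ash | 8.00 | 78.5 | 21.5 |
| ash | 12.0 | 69.7 | 29.3 |

(scatter of a reading: 0.3 percentage points)

- a reading or a percentage of product counts all its forms, free or not
- the reaction counts as stopped when no species that holds the starting material changes by six tenths of a point or more over the second half of the time

- at 30 h, what has stopped the reaction, if anything has (all of the starting material has reacted / it is still moving / the reagent has run out first / forward and back rates have come level / no working catalyst is left)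
- part of the starting material gone at 30 h
- the product standing at 30 h, as a percentage of the starting material charged

I assume one reagent per product, and then the charges give a ceiling, the reagent charge divided by the starting material charge, 60.0% of the starting material, with the reagent as limiting reagent. I replace the curve by its mean: the share of reagent left falls with one constant, read from elm's product at 15.0 h, 0.115 h⁻¹. That share is 17.8% there, and twice the time squares it to 3.18%, so my own figure for elm's product at 30 h is 58.1%, a rise of 8.8 percentage points that the stopping rule counts as still moving.

The mean has its error: it gives 26.2% at 5.00 h against the reading 25.4%, while a constant read at that point instead gives 57.8% at 30 h. The constant read at 15.0 h, scaled by the catalyst ratio, gives 29.1% for ash at 12.0 h against the reading 29.3%. So I let elm run and plan more reagent for the next wells.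

The forecast reckons its own way and says it is still moving, with 58% gone and 58% of product, from a plateau that “points to the reagent limit rather than an equilibrium”.

In the flask at 30 h the answer is that it is still moving, with 58.4% gone and 58.4% of product, under the ceiling of 60.0%.

    reagent + free catalyst ⇌ catalyst intermediate A (K = 3.50 L mol⁻¹, k = 749 L mol⁻¹ h⁻¹)
    starting material + catalyst intermediate A ⇌ catalyst intermediate B (K = 23.9 L mol⁻¹, k = 91700 L mol⁻¹ h⁻¹)
    2 free catalyst ⇌ resting dimer, settled at all times (K = 900 L mol⁻¹)
    free catalyst → spent catalyst (k = 4.42 × 10⁻⁴ h⁻¹)
    catalyst intermediate B → free catalyst + product (k = 498 h⁻¹)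
    crystals ⇌ product, rate k6*(cs6 - [product]) while solid is left; crystals form when [product] > cs6 (solubility = 0.240 M, k = 10.5 h⁻¹)

In the flask the forward rate alone of the step from reagent and free catalyst to catalyst intermediate A gave a reagent half-life of 5.7 h at 6.13 h, and the reagent stood at 17.8% of its charge at 15.0 h and 2.7% at 30.0 h, less than the 42% of its own charge of starting material left. The step from catalyst intermediate B to free catalyst and product had 85% of its turnover up to 30 h behind it at 15.0 h. In the neighbour flask with 1.2 M of starting material and the other charges as before, the ceiling falls to 25.0%, and the share of reagent left that I reckoned for elm, taken over unchanged, gives 24.2%; that neighbour flask gives 24.5%, with 2.2% of its reagent left.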